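## Retrosynthetic overview

1. The α-methylene-ε-lactone is closed last (C16 acid onto the tertiary C12–OH); the two acetates come from a C3/C11 diol.
2. The 14-membered carbocycle comes from a 14-membered allylic macrolactone (C11 ester of the C19 allylic alcohol) by carbonyl methylenation and Claisen [3,3] rearrangement. This forms C9–C10, the C8 exo-methylene and the C11 ketone in one event.
3. The macrolactone comes from intramolecular carboxylate alkylation of a seco acid, itself made by aldol union, oxidation and retro-Claisen opening of a carvone-derived cyclohexanone (C11, C12, C13, C14, C1, C2) with a tetrahydrofuran aldehyde (C3–C9).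
4. East half from (R)-carvone: C1 is bought, C12 is set by epoxidation anti to it. West half from (R)-linalool: C4 is bought, C7 is set by an Os-catalysed cis oxidative cyclization. C3 and C11 are set by ketone reductions controlled by C4 and C12.
5. Ring order: tetrahydrofuran → (carvone ring opened) → macrolactone → carbocycle (Claisen) → ε-lactone.

Assumptions: cembrane numbering of the target is used throughout (C1 = ring CH bearing the acrylate carbon C15; C16 = lactone C=O; C17 = its methylene; C18/C19/C20 = substituent carbons on C4/C8/C12). Only starting materials, intermediates and the target are numbered; reagents are named in each step.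

## Route

**Step 1**
Reactants: 1, (R)-(−)-carvone
Product: 2, (1R,4R,6R)-1-methyl-4-(prop-1-en-2-yl)-7-oxabicyclo[4.1.0]heptan-2-one
Conditions: 30% H2O2, NaOH, MeOH, 0 °C
Reagents that add atoms: hydrogen peroxide, OO
Why: Weitz–Scheffer nucleophilic epoxidation; hydroperoxide adds to the enone face anti to the isopropenyl group, so the tertiary C–O bond (future C12–O) is set trans to the bought centre (future C1).

**Step 2**
Reactants: 2
Product: 3, (1R,4R)-1-methyl-4-(prop-1-en-2-yl)cyclohexane-1,2-diol (C2 epimers)
Conditions: LiAlH4, THF, 0 °C → rt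
Reagents that add atoms: none (hydride only)
Why: Ketone reduction plus hydride opening of the epoxide at its less substituted carbon leaves the tertiary C–O bond intact, so C12 keeps its configuration.

**Step 3**
Reactants: 3
Product: 4, (2R,5R)-2-hydroxy-2-methyl-5-(prop-1-en-2-yl)cyclohexan-1-one
Conditions: SO3·pyridine, DMSO, i-Pr2NEt, CH2Cl2, 0 °C
Reagents that add atoms: none
Why: Parikh–Doering oxidation touches only the secondary alcohol and does not cleave the diol; both carbinol epimers converge.

**Step 4**
Reactants: 4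
Product: 5, (2R,5R)-2-hydroxy-5-(3-hydroxyprop-1-en-2-yl)-2-methylcyclohexan-1-one
Conditions: SeO2 (0.5 equiv), t-BuOOH, CH2Cl2, rt
Reagents that add atoms: selenium dioxide, O=[Se]=O; tert-butyl hydroperoxide, CC(C)(C)OO
Why: SeO2 allylic oxidation (ene, then [2,3] shift) of the isopropenyl methyl installs the future C16 oxygen now, because later a second 1,1-disubstituted alkene would compete.

**Step 5**
Reactants: 5
Product: 6, (2R,5R)-5-[3-(tert-butyldimethylsilyloxy)prop-1-en-2-yl]-2-hydroxy-2-methylcyclohexan-1-one
Conditions: TBSCl, imidazole, DMF, 0 °C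
Reagents that add atoms: TBSCl, CC(C)(C)[Si](C)(C)Cl
Why: Selective silylation of the primary allylic alcohol; the tertiary alcohol is left free.

**Step 6**
Reactants: 7, (R)-(−)-linalool
Product: 8, (3R)-3,7-dimethyloct-6-ene-1,2,3-triol (C2 epimers)
Conditions: VO(acac)2 (2 mol %), t-BuOOH (1.1 equiv), CH2Cl2, 0 °C; then 3% aq HClO4, THF, 0 °C
Reagents that add atoms: tert-butyl hydroperoxide, CC(C)(C)OO; water, O
Why: Hydroxyl-directed vanadium epoxidation selects the allylic vinyl group over the remote trisubstituted alkene, and acid hydrolysis opens the epoxide; the new carbinol centre is destroyed in step 11.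

**Step 7**
Reactants: 8
Product: 9, 1-[(2R,5S)-5-(2-hydroxypropan-2-yl)-2-methyloxolan-2-yl]ethane-1,2-diol
Conditions: K2OsO2(OH)4 (5 mol %), pyridine N-oxide, citric acid, Cu(OTf)2, MeCN/pH 6.5 buffer, 60 °C
Reagents that add atoms: pyridine N-oxide (oxygen source via Os=O), [O-][n+]1ccccc1
Why: Os(VI) oxidative cyclization; the C3/C4 glycolate adds across the alkene in an intramolecular [3+2] step with both side arms bound to one osmium, which enforces the 2,5-cis tetrahydrofuran and sets C7 from C4.

**Step 8**
Reactants: 9
Product: 10, 2-[(2S,5R)-5-(2,2-dimethyl-1,3-dioxolan-4-yl)-5-methyloxolan-2-yl]propan-2-ol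
Conditions: 2,2-dimethoxypropane, PPTS, acetone, rt
Reagents that add atoms: 2,2-dimethoxypropane, COC(C)(C)OC
Why: Acetonide formation masks only the terminal 1,2-diol; the tertiary alcohol cannot form a dioxolane.

**Step 9**
Reactants: 10
Product: 11, 4-[(2R,5S)-2-methyl-5-(prop-1-en-2-yl)oxolan-2-yl]-2,2-dimethyl-1,3-dioxolane
Conditions: Burgess reagent, toluene, 70 °C
Reagents that add atoms: none
Why: Syn-elimination of the tertiary alcohol goes toward a methyl group (six available H) and not toward the ether-bearing C7–H.

**Step 10**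
Reactants: 11
Product: 12, 4-[(2R,5S)-5-(3-chloroprop-1-en-2-yl)-2-methyloxolan-2-yl]-2,2-dimethyl-1,3-dioxolane
Conditions: Ca(OCl)2, solid CO2, CH2Cl2/H2O, 0 °C
Reagents that add atoms: calcium hypochlorite, [Ca+2].[O-]Cl.[O-]Cl
Why: Ene-type allylic chlorination by HOCl on the only alkene present gives the 2-(chloromethyl)allyl unit.

**Step 11**
Reactants: 12
Product: 13, (2R,5S)-5-(3-chloroprop-1-en-2-yl)-2-methyloxolane-2-carbaldehyde
Conditions: H5IO6, EtOAc, rt
Reagents that add atoms: none
Why: Periodic acid hydrolyses the terminal acetonide and cleaves the glycol in one operation; the aldehyde has a quaternary α-carbon and cannot epimerise.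

**Step 12**
Reactants: 6; 13
Product: 14, aldol adduct: cyclohexanone 6 carrying at C6 (target C2) a CH(OH) group (target C3) bonded to C2 of the oxolane of 13 (mixture at the two new centres)
Conditions: LDA (2.1 equiv), THF, −78 °C; then 13
Reagents that add atoms: none (apart from 13)
Why: Aldol addition of the alkoxide/enolate dianion; the ketone has only one enolisable side, and both new centres are erased in steps 13–14.

**Step 13**
Reactants: 14
Product: 15, the corresponding 2-acylcyclohexanone (C11/C3 1,3-diketone)
Conditions: Dess–Martin periodinane, NaHCO3, CH2Cl2, rt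
Reagents that add atoms: none
Why: Oxidation of the secondary carbinol; the tertiary alcohol and the allylic chloride are inert.

**Step 14**
Reactants: 15
Product: 16, (2R,5R)-5-[3-(TBS-oxy)prop-1-en-2-yl]-7-[(2R,5S)-5-(3-chloroprop-1-en-2-yl)-2-methyloxolan-2-yl]-2-hydroxy-2-methyl-7-oxoheptanoic acid
Conditions: LiOH, THF/H2O, 0 °C → rt
Reagents that add atoms: lithium hydroxide/water, [Li+].[OH-]
Why: Retro-Claisen ring opening; hydroxide adds to the more reactive, less hindered α-hydroxy cyclohexanone carbonyl (C11) and expels the C3 ketone enolate, giving the C11 acid and C2 methylene without touching C1 or C12.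

**Step 15**
Reactants: 16
Product: 17, 14-membered macrolactone (C11 carboxyl esterified by C19; C3 ketone; 1R,4R,7S,12R)
Conditions: Cs2CO3, Bu4NI (cat.), DMF (2 mM), 60 °C
Reagents that add atoms: none
Why: Macrolactonization by intramolecular SN2 of the caesium carboxylate on the primary allylic chloride; the alcohols need no protection.

**Step 16**
Reactants: 17
Product: 18, (3S)-alcohol of 17
Conditions: Zn(BH4)2, Et2O, −40 °C
Reagents that add atoms: none (hydride only)
Why: Chelation-controlled reduction; zinc bridges the C3 carbonyl and the ring oxygen on C4, and hydride enters from the exposed methyl face of this chelate, giving the 3S,4R (anti) arrangement.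

**Step 17**
Reactants: 18
Product: 19, 3,12-bis(trimethylsilyl) ether of 18
Conditions: TMSOTf, 2,6-lutidine, CH2Cl2, −78 → 0 °C
Reagents that add atoms: TMSOTf, C[Si](C)(C)OS(=O)(=O)C(F)(F)F
Why: Both free hydroxyls are masked so the lactone is the only group that reacts with the titanium reagent.

**Step 18**
Reactants: 19
Product: 20, macrocyclic allyl vinyl ether (lactone C11=O replaced by C11=C10H2)
Conditions: Cp2TiMe2 (3 equiv), toluene, 75 °C, dark
Reagents that add atoms: dimethyltitanocene (delivers CH2 = C10), C[Ti](C)(C1C=CC=C1)C1C=CC=C1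
Why: Petasis carbonyl methylenation of the only ester turns the allyl ester into an allyl vinyl ether and supplies the missing carbon C10.

**Step 19 (key step)**
Reactants: 20
Product: 21, 14-membered carbocyclic C11 ketone with C8 exo-methylene (1R,3S,4R,7S,12R)
Conditions: xylenes, BHT, trace Et3N, 150 °C, sealed tube
Reagents that add atoms: none
Why: Claisen [3,3]-sigmatropic rearrangement forms C9–C10, breaks O–C19 and gives the C11 ketone and C8=C19 methylene; ring size is unchanged and no stereocentre is involved.

**Step 20**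
Reactants: 21
Product: 22, 3,11,12-triol with the 16-O-TBS ether retained (1R,3S,4R,7S,11R,12R)
Conditions: L-Selectride, THF, −78 °C; then K2CO3, MeOH, rt
Reagents that add atoms: none (hydride only)
Why: Felkin–Anh reduction; the bulky hydride attacks anti to the non-chelating C12–OSiMe3 group and past the C12 methyl, giving the 11R,12R (syn) relationship; methanolysis then removes both TMS ethers.

**Step 21**
Reactants: 22
Product: 23, 3,11-diacetate
Conditions: Ac2O, pyridine, DMAP (cat.), CH2Cl2, 0 °C → rt
Reagents that add atoms: acetic anhydride, CC(=O)OC(C)=O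
Why: Acetylation of the two secondary alcohols; the tertiary C12–OH does not react under these conditions.

**Step 22**
Reactants: 23
Product: 24, 12,16-diol diacetate
Conditions: HF·pyridine, THF/pyridine, 0 °C → rt
Reagents that add atoms: none
Why: Acidic fluoride removes the primary TBS ether without acetate migration.

**Step 23**
Reactants: 24
Product: 25, seco acid (C16 carboxylic acid, free C12–OH)
Conditions: TEMPO (cat.), PhI(OAc)2, MeCN/H2O, rt
Reagents that add atoms: water, O
Why: Oxoammonium oxidation takes the primary allylic alcohol to the acrylic acid; no secondary alcohol is free, so the unwanted C16-to-C3 lactol cannot form.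

**Step 24**
Reactants: 25
Product: 26, Granosolide B
Conditions: 2,4,6-trichlorobenzoyl chloride, Et3N, THF, rt; then DMAP, toluene (1 mM), 80 °C
Reagents that add atoms: none
Why: Yamaguchi lactonization onto the only free hydroxyl (C12) closes the seven-membered α-methylene lactone with retention at C12.

## Compound list

1 | (R)-(−)-carvone | CC1=CC[C@H](CC1=O)C(C)=C | starting material
2 | trans-carvone epoxide (1R,4R,6R) | C[C@@]12O[C@@H]1C[C@H](CC2=O)C(C)=C | intermediate
3 | (1R,4R)-p-menth-8-ene-1,2-diol (C2 epimers) | C[C@@]1(O)CC[C@H](CC1O)C(C)=C | intermediate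
4 | (2R,5R)-2-hydroxy-2-methyl-5-isopropenylcyclohexanone | C[C@@]1(O)CC[C@H](CC1=O)C(C)=C | intermediate
5 | (2R,5R)-2-hydroxy-5-(3-hydroxyprop-1-en-2-yl)-2-methylcyclohexanone | C[C@@]1(O)CC[C@H](CC1=O)C(=C)CO | intermediate
6 | mono-TBS ether of 5 (East fragment) | C[C@@]1(O)CC[C@H](CC1=O)C(=C)CO[Si](C)(C)C(C)(C)C | intermediate
7 | (R)-(−)-linalool | C=C[C@](C)(O)CCC=C(C)C | starting material
8 | (3R)-3,7-dimethyloct-6-ene-1,2,3-triol | OCC(O)[C@](C)(O)CCC=C(C)C | intermediate
9 | cis-THF triol (2R,5S) | OCC(O)[C@@]1(C)CC[C@H](O1)C(C)(C)O | intermediate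
10 | acetonide of 9 | CC1(C)OCC(O1)[C@@]1(C)CC[C@H](O1)C(C)(C)O | intermediate
11 | isopropenyl THF acetonide | CC1(C)OCC(O1)[C@@]1(C)CC[C@H](O1)C(C)=C | intermediate
12 | allylic chloride acetonide | CC1(C)OCC(O1)[C@@]1(C)CC[C@H](O1)C(=C)CCl | intermediate
13 | (2R,5S)-5-(3-chloroprop-1-en-2-yl)-2-methyloxolane-2-carbaldehyde (West fragment) | O=C[C@@]1(C)CC[C@H](O1)C(=C)CCl | intermediate
14 | aldol adduct | C[C@@]1(O)CC[C@H](C(C1=O)C(O)[C@@]2(C)CC[C@H](O2)C(=C)CCl)C(=C)CO[Si](C)(C)C(C)(C)C | intermediate
15 | 1,3-diketone | C[C@@]1(O)CC[C@H](C(C1=O)C(=O)[C@@]2(C)CC[C@H](O2)C(=C)CCl)C(=C)CO[Si](C)(C)C(C)(C)C | intermediate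
16 | seco chloro acid | OC(=O)[C@](C)(O)CC[C@H](CC(=O)[C@@]1(C)CC[C@H](O1)C(=C)CCl)C(=C)CO[Si](C)(C)C(C)(C)C | intermediate
17 | macrolactone, C3 ketone | O=C1OCC(=C)[C@@H]2CC[C@@](C)(O2)C(=O)C[C@@H](CC[C@@]1(C)O)C(=C)CO[Si](C)(C)C(C)(C)C | intermediate
18 | macrolactone, (3S)-alcohol | O=C1OCC(=C)[C@@H]2CC[C@@](C)(O2)[C@@H](O)C[C@@H](CC[C@@]1(C)O)C(=C)CO[Si](C)(C)C(C)(C)C | intermediate
19 | bis-TMS macrolactone | O=C1OCC(=C)[C@@H]2CC[C@@](C)(O2)[C@@H](O[Si](C)(C)C)C[C@@H](CC[C@@]1(C)O[Si](C)(C)C)C(=C)CO[Si](C)(C)C(C)(C)C | intermediate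
20 | macrocyclic allyl vinyl ether | C=C1OCC(=C)[C@@H]2CC[C@@](C)(O2)[C@@H](O[Si](C)(C)C)C[C@@H](CC[C@@]1(C)O[Si](C)(C)C)C(=C)CO[Si](C)(C)C(C)(C)C | intermediate
21 | carbocyclic C11 ketone (Claisen product) | O=C1CCC(=C)[C@@H]2CC[C@@](C)(O2)[C@@H](O[Si](C)(C)C)C[C@@H](CC[C@@]1(C)O[Si](C)(C)C)C(=C)CO[Si](C)(C)C(C)(C)C | intermediate
22 | 3,11,12-triol, 16-O-TBS | O[C@@H]1CCC(=C)[C@@H]2CC[C@@](C)(O2)[C@@H](O)C[C@@H](CC[C@@]1(C)O)C(=C)CO[Si](C)(C)C(C)(C)C | intermediate
23 | 3,11-diacetate, 16-O-TBS | CC(=O)O[C@@H]1CCC(=C)[C@@H]2CC[C@@](C)(O2)[C@@H](OC(C)=O)C[C@@H](CC[C@@]1(C)O)C(=C)CO[Si](C)(C)C(C)(C)C | intermediate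
24 | 12,16-diol diacetate | CC(=O)O[C@@H]1CCC(=C)[C@@H]2CC[C@@](C)(O2)[C@@H](OC(C)=O)C[C@@H](CC[C@@]1(C)O)C(=C)CO | intermediate
25 | seco acid diacetate | CC(=O)O[C@@H]1CCC(=C)[C@@H]2CC[C@@](C)(O2)[C@@H](OC(C)=O)C[C@@H](CC[C@@]1(C)O)C(=C)C(O)=O | intermediate
26 | Granosolide B (1R,3S,4R,7S,11R,12R) | C=C1C(=O)O[C@]2(C)CC[C@@H]1C[C@H](OC(C)=O)[C@@]1(C)CC[C@H](O1)C(=C)CC[C@H]2OC(C)=O | target

## Summary

Total steps: 24 (East 1–5, West 6–11, union and endgame 12–24).
Longest linear sequence: 19 steps, from (R)-linalool (steps 6–11, then 12–24).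

Steps most likely to fail:

1. **Step 14 (retro-Claisen).** Hydroxide could attack the C3 ketone instead of C11, or displace the allylic chloride. Fallback: open the carvone ring regiospecifically before fragment union. α-Sulfonylate ketone 6, cleave the β-keto sulfone with LiOH (only one carbonyl can be attacked), acylate the resulting sulfone anion with the acid fluoride corresponding to 13, and remove the sulfone with Al–Hg to reach the same C3 ketone.
2. **Steps 18–19 (methylenation of the hindered macrolactone and transannular Claisen).** Fallback: a decarboxylative Carroll rearrangement. Convert the C11 acid of 16 to its acyl Meldrum's acid, trap intramolecularly with the C19 allylic alcohol (chloride first hydrolysed) to give a 16-membered β-keto lactone, and heat to effect [3,3] shift and loss of CO2 to ketone 21. This avoids titanium reagents and tolerates other esters.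
3. **Step 24 (seven-membered lactonization onto a tertiary alcohol).** Fallback: build the lactone by carbonylation instead of acylation. Ozonolyse the carvone isopropenyl to an acetyl group at the start and carry it as a ketal; late in the route convert it to the kinetic vinyl triflate and close the ring by Pd(0)/CO intramolecular alkoxycarbonylation onto C12–OH.

The C11 reduction (step 20) is the least certain stereochemical step: the Felkin preference rests on methyl versus ring CH2 at C12 and could be overridden by the macrocycle conformation.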